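**Assumptions (one line each)**
- Skeleton numbering used throughout: C1 (pyran CH–O) – C2 (C=O) – C3 (CHMe) – C4=C5 – C6 (CMe2) – C7 (THF CH–O) – C8 – C9 – C10 (THF C(Me)–O) – C11 (CHOH) – C12 (hemiketal) – C13 (CH–O-acyl) – C14 (CHMe) – C15 (CH2) – back to C1. Target = 1R,3S,7S,10R,11S,12R,13R,14R, 4E.
- Where the hand of a chiral catalyst is named, the enantiomer given follows the usual mnemonic for that catalyst; the antipode is equally available if the observed sense is opposite.

**Retrosynthetic overview**
1. Target ⇐ C2 carbinol oxidation and C13 esterification of a macrocycle closed last by RCM at C4=C5.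
2. Pyran hemiketal (C12-OH, C13-OH) ⇐ reagent-controlled epoxidation/hydration of a 6-substituted glycal. C11–C12 ⇐ chelation-controlled addition of a 2-metallo-glycal (C12 acyl-anion equivalent) to a THF aldehyde.
3. THF aldehyde-ester (C5–C11) ⇐ oxidative excision of the ketone bridge of an 8-oxabicyclo[3.2.1]octanone ⇐ enantioselective dearomative (4+3) cycloaddition of 2-methylfuran with the 1,1-dimethyl-oxyallyl from 3-bromo-3-methylbutan-2-one (key step: sets the cis-THF, C7, C10 and the C6 quaternary carbon at once).
4. Glycal (C12–C15, C1–C4) ⇐ Cu–box inverse-demand hetero-Diels–Alder, hydrogenation, crotylboration.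
5. Ring order: THF (as oxabicycle) → dihydropyran (separate branch) → tetrahydropyran hemiketal → 15-membered carbocycle.

---

## Branch A – THF fragment

**Step 1**
Reactants: 1 (2-methylfuran, 5 equiv), 2 (3-bromo-3-methylbutan-2-one)
Product: 3, (1S,5S)-1,4,4-trimethyl-8-oxabicyclo[3.2.1]oct-6-en-3-one
Conditions: quinidine- or quinine-derived 3,5-(CF3)2C6H3-squaramide (10 mol %; pseudoenantiomer as required for (1S,5S)-3), Na2CO3 (2 equiv), PhCF3, 0 °C → rt
Reagents that add atoms: none
Why: Proposed new method: the catalyst's quinuclidine enolises 2 at CH3, the tertiary bromide ionises, and the resulting oxyallyl is held through its oxygen by the two squaramide N–H bonds in the chiral pocket. This weakly electrophilic, H-bonded oxyallyl should behave like the CF3CH2OH-solvated one of the racemic amine/fluoro-alcohol (Föhlisch-type) (4+3) and add to the furan in a near-concerted way, one enantiotopic face being blocked. Regiochemistry is steric (the CMe2 terminus bonds to the unsubstituted furan C5, avoiding vicinal quaternary carbons); the cis bridgeheads (future C7, C10) are fixed by the cycloaddition. Closest known chemistry: racemic α-haloketone/base (4+3) cycloadditions with furans, and hydrogen-bond-donor or amine-catalysed enantioselective (4+3)/(5+2) cycloadditions of oxyallyl-type cations.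

**Step 2**
Reactants: 3
Product: 4, (1R,5S)-1,4,4-trimethyl-8-oxabicyclo[3.2.1]octan-3-one
Conditions: H2 (1 atm), 10 % Pd/C, EtOAc, rt
Reagents that add atoms: none
Why: Simple catalytic hydrogenation of the strained cis-disubstituted alkene; no stereocentre is created (descriptor change at C1 is CIP only).

**Step 3**
Reactants: 4
Product: 5, (1R,5S)-2-hydroxy-1,4,4-trimethyl-8-oxabicyclo[3.2.1]octan-3-one (C2 epimer inconsequential)
Conditions: KHMDS, THF, −78 °C; then 2-(phenylsulfonyl)-3-phenyloxaziridine
Reagents that add atoms: Davis oxaziridine, O=S(=O)(c1ccccc1)N1OC1c1ccccc1 (delivers O)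
Why: Davis enolate hydroxylation; the ketone has only one enolisable position (the other α-carbon is CMe2), and the bridged geometry keeps the enolate from β-eliminating the ether bridge at −78 °C.

**Step 4**
Reactants: 5
Product: 6, methyl 2-[(2S,5R)-5-formyl-5-methyloxolan-2-yl]-2-methylpropanoate
Conditions: Pb(OAc)4, MeOH–PhH (1:1), 0 °C → rt
Reagents that add atoms: methanol, CO
Why: Criegee-type cleavage of the α-hydroxy ketone (via its methyl hemiketal) gives the methyl ester (C5) and the non-enolisable aldehyde (C11) in differentiated form; C7 and C10 are untouched.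

## Branch B – glycal fragment

**Step 5**
Reactants: 7 ((E)-1-bromoprop-1-ene), 8 (diethyl oxalate, 3 equiv)
Product: 9, ethyl (E)-2-oxopent-3-enoate
Conditions: t-BuLi (2 equiv), Et2O, −78 °C; cannulate into 8, Et2O, −78 °C; AcOH quench
Reagents that add atoms: none
Why: Stereoretentive Br–Li exchange and mono-acylation of the alkenyllithium by excess oxalate (the tetrahedral intermediate survives until quench) give the β,γ-unsaturated α-keto ester.

**Step 6**
Reactants: 9, 10 (ethyl vinyl ether, 3 equiv)
Product: 11, ethyl (2S,4S)-2-ethoxy-4-methyl-3,4-dihydro-2H-pyran-6-carboxylate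
Conditions: [Cu((R,R)-t-Bu-box)](OTf)2 (2 mol %), 3 Å MS, THF, 0 °C
Reagents that add atoms: none
Why: Cu(II)–bis(oxazoline)-catalysed inverse-electron-demand hetero-Diels–Alder reaction; the chelated keto ester is attacked on one face (sets C14) through an endo transition state (OEt cis to Me).

**Step 7**
Reactants: 11
Product: 12, ethyl (2R,4R,6S)-6-ethoxy-4-methyloxane-2-carboxylate (all-cis)
Conditions: H2 (1 atm), 10 % Pd/C, EtOAc, rt
Reagents that add atoms: none
Why: Hydrogenation of the enol ether from the face opposite the OEt and Me groups sets C1 with its carbon substituent cis to the C14 methyl.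

**Step 8**
Reactants: 12
Product: 13, (2R,4R,6S)-6-ethoxy-4-methyloxane-2-carbaldehyde
Conditions: DIBAL-H (1.1 equiv), CH2Cl2, −78 °C; Rochelle salt
Reagents that add atoms: none
Why: Partial reduction of an α-alkoxy ester; the chelated aluminium hemiacetal stops at the aldehyde, and the acetal is inert.

**Step 9**
Reactants: 13
Product: 14, (1S,2S)-1-[(2R,4R,6S)-6-ethoxy-4-methyloxan-2-yl]-2-methylbut-3-en-1-ol
Conditions: (E)-crotyl-B(dIpc)2 [from (−)-Ipc2BOMe, trans-2-butene, n-BuLi/KOt-Bu, BF3·OEt2], THF, −78 °C; then NaOH, H2O2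
Reagents that add atoms: (E)-crotyldiisopinocampheylborane, C/C=C/CB(C1CC2CC(C1C)C2(C)C)C1CC2CC(C1C)C2(C)C (transfers C4H7)
Why: Brown crotylboration through a closed chair transition state; the (E)-reagent gives the anti C2-OH/C3-Me pair and the Ipc ligands control the face, setting C3 (S); C2 is oxidised later.

**Step 10**
Reactants: 14
Product: 15, tert-butyl(dimethyl){[(1S,2S)-2-methyl-1-[(2R,4R)-4-methyl-3,4-dihydro-2H-pyran-2-yl]but-3-en-1-yl]oxy}silane
Conditions: TBSOTf (1.2 equiv), i-Pr2NEt (4 equiv), CH2Cl2, −78 → 0 °C; then TMSOTf (1.5 equiv), 0 °C → rt (one pot)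
Reagents that add atoms: TBSOTf, CC(C)(C)[Si](C)(C)OS(=O)(=O)C(F)(F)F
Why: Silylation of the carbinol, then silyl-triflate/amine conversion of the cyclic acetal into the enol ether (oxocarbenium formation, loss of EtOTMS, deprotonation at C13) unveils the glycal without touching C1 or C14.

## Union and endgame

**Step 11**
Reactants: 15 (1.3 equiv), 6
Product: 16, methyl 2-[(2S,5R)-5-{(S)-hydroxy[(2R,4R)-2-{(1S,2S)-1-[(tert-butyldimethylsilyl)oxy]-2-methylbut-3-en-1-yl}-4-methyl-3,4-dihydro-2H-pyran-6-yl]methyl}-5-methyloxolan-2-yl]-2-methylpropanoate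
Conditions: 15, t-BuLi, THF, −78 → 0 °C; MgBr2·OEt2, −78 °C; then 6, −78 °C
Reagents that add atoms: none
Why: α-Lithiation of the cyclic enol ether gives a C12 acyl-anion equivalent; after transmetalation it adds to the aldehyde under Cram-chelate control (Mg bridges C=O and the THF oxygen; attack from the methyl face, anti to the ring CH2 and the C7 side chain), giving 11S. The hindered neopentyl ester is untouched at −78 °C.

**Step 12**
Reactants: 16
Product: 17, the C5 vinyl analogue of 16 (CO2Me replaced by CH=CH2; C11-OH free, enol ether and OTBS intact)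
Conditions: DIBAL-H (2.5 equiv), CH2Cl2, −78 °C; then Ph3P=CH2 (from Ph3PCH3Br/KHMDS, 5 equiv), THF, −78 °C → rt (one pot)
Reagents that add atoms: methylenetriphenylphosphorane, C=P(c1ccccc1)(c1ccccc1)c1ccccc1
Why: The α-quaternary ester gives a stable aluminium hemiacetal that releases the aldehyde in the presence of the ylide (one-pot reduction–Wittig methylenation), so the neopentyl aldehyde is never isolated.

**Step 13**
Reactants: 17
Product: 18, acyclic diene hemiketal: pyran with 12-OH (axial), 13-OH and 11-OH, 2-OTBS, vinyl groups at C3 and C6 (1R,2S,3S,7S,10R,11S,12S,13R,14R; 12S is a CIP change only)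
Conditions: D-fructose-derived Shi ketone (30 mol %), Oxone, K2CO3, Bu4NHSO4, MeCN–DMM / aq. Na2B4O7–EDTA buffer (pH 10.5), 0 °C
Reagents that add atoms: Oxone (KHSO5), [K+].OOS(=O)(=O)[O-] (epoxide O); water, O (hydrolytic opening)
Why: Shi epoxidation of the electron-rich trisubstituted enol ether (terminal vinyl groups are unreactive). By the spiro transition-state model, this ketone delivers oxygen to the face that places C13–O cis to the C14 methyl. The glycal epoxide hydrolyses in the buffer and the hemiketal equilibrates to the anomerically favoured axial-OH/equatorial-C11 form.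

**Step 14**
Reactants: 18
Product: 19, macrocyclic triol: (4E)-15-membered carbocycle with 7,10-epoxy (THF) and 1,12-epoxy (pyran) bridges; 2-OTBS, 11-OH, 12-OH, 13-OH
Conditions: Grubbs II (15 mol %), CH2Cl2 (1 mM), 40 °C
Reagents that add atoms: none
Why: Ring-closing metathesis; the cis-THF and the cis-2,6-pyran hold both chains on one side, and the 15-membered ring forms as the E-alkene. The neopentyl vinyl group is engaged intramolecularly after initiation at the C4 vinyl.

**Step 15**
Reactants: 19, 20 ((E)-3-methylpent-2-enoic acid)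
Product: 21, 13-O-[(E)-3-methylpent-2-enoyl] ester of 19
Conditions: 20, 2,4,6-Cl3C6H2COCl, Et3N, THF; then 19, DMAP, toluene, rt
Reagents that add atoms: none (20 is a numbered reactant)
Why: Yamaguchi esterification selective for the C13 secondary alcohol; C11-OH is flanked by two fully substituted carbons and C12-OH is a tertiary hemiketal hydroxyl.

**Step 16**
Reactants: 21
Product: 22, the C2 alcohol (desilylated 21)
Conditions: HF·pyridine, pyridine/THF, 0 °C → rt
Reagents that add atoms: none
Why: Buffered fluoride desilylation tolerates the hemiketal and the dienoate ester; no epimerisable centre exists yet.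

**Step 17**
Reactants: 22
Product: 23, tonantzitlolone A
Conditions: Dess–Martin periodinane (1.3 equiv), NaHCO3, CH2Cl2, 0 °C
Reagents that add atoms: none
Why: Neutral oxidation of the C2 carbinol gives the β,γ-unsaturated ketone without epimerising C1 or C3; the far more hindered C11-OH and the tertiary C12-OH are expected to be spared under stoichiometric control.

---

## Compound list

1 | 2-methylfuran | Cc1ccco1 | starting material
2 | 3-bromo-3-methylbutan-2-one | CC(=O)C(C)(C)Br | starting material
3 | (1S,5S)-1,4,4-trimethyl-8-oxabicyclo[3.2.1]oct-6-en-3-one | O=C1C[C@@]2(C)C=C[C@H](O2)C1(C)C | intermediate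
4 | (1R,5S)-1,4,4-trimethyl-8-oxabicyclo[3.2.1]octan-3-one | O=C1C[C@@]2(C)CC[C@H](O2)C1(C)C | intermediate
5 | (1R,5S)-2-hydroxy-1,4,4-trimethyl-8-oxabicyclo[3.2.1]octan-3-one | O=C1C(O)[C@@]2(C)CC[C@H](O2)C1(C)C | intermediate
6 | methyl 2-[(2S,5R)-5-formyl-5-methyloxolan-2-yl]-2-methylpropanoate | O=C[C@@]1(C)CC[C@H](O1)C(C)(C)C(=O)OC | intermediate
7 | (E)-1-bromoprop-1-ene | C/C=C/Br | starting material
8 | diethyl oxalate | CCOC(=O)C(=O)OCC | starting material
9 | ethyl (E)-2-oxopent-3-enoate | C/C=C/C(=O)C(=O)OCC | intermediate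
10 | ethyl vinyl ether | C=COCC | starting material
11 | ethyl (2S,4S)-2-ethoxy-4-methyl-3,4-dihydro-2H-pyran-6-carboxylate | C1[C@H](C)C=C(C(=O)OCC)O[C@@H]1OCC | intermediate
12 | ethyl (2R,4R,6S)-6-ethoxy-4-methyloxane-2-carboxylate | C1[C@H](C)C[C@H](C(=O)OCC)O[C@@H]1OCC | intermediate
13 | (2R,4R,6S)-6-ethoxy-4-methyloxane-2-carbaldehyde | C1[C@H](C)C[C@H](C=O)O[C@@H]1OCC | intermediate
14 | (1S,2S)-1-[(2R,4R,6S)-6-ethoxy-4-methyloxan-2-yl]-2-methylbut-3-en-1-ol | C1[C@H](C)C[C@H]([C@@H](O)[C@@H](C)C=C)O[C@@H]1OCC | intermediate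
15 | TBS ether of (1S,2S)-2-methyl-1-[(2R,4R)-4-methyl-3,4-dihydro-2H-pyran-2-yl]but-3-en-1-ol | C1=C[C@H](C)C[C@H]([C@@H](O[Si](C)(C)C(C)(C)C)[C@@H](C)C=C)O1 | intermediate
16 | coupled glycal–THF ester, 11S carbinol (name in Step 11) | C1(=C[C@H](C)C[C@@H](O1)[C@@H](O[Si](C)(C)C(C)(C)C)[C@@H](C)C=C)[C@@H](O)[C@@]2(C)CC[C@H](O2)C(C)(C)C(=O)OC | intermediate
17 | C5-vinyl analogue of 16 | C1(=C[C@H](C)C[C@@H](O1)[C@@H](O[Si](C)(C)C(C)(C)C)[C@@H](C)C=C)[C@@H](O)[C@@]2(C)CC[C@H](O2)C(C)(C)C=C | intermediate
18 | acyclic diene hemiketal triol, 2-OTBS | O[C@@H]1[C@H](C)C[C@H]([C@@H](O[Si](C)(C)C(C)(C)C)[C@@H](C)C=C)O[C@]1(O)[C@@H](O)[C@@]2(C)CC[C@H](O2)C(C)(C)C=C | intermediate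
19 | (4E)-macrocyclic triol, 2-OTBS | O[C@@H]1[C@H](C)C[C@H]2O[C@]1(O)[C@@H](O)[C@@]1(C)CC[C@H](O1)C(C)(C)/C=C/[C@H](C)[C@@H]2O[Si](C)(C)C(C)(C)C | intermediate
20 | (E)-3-methylpent-2-enoic acid | CC/C(C)=C/C(=O)O | starting material
21 | 13-O-[(E)-3-methylpent-2-enoyl]-2-O-TBS macrocycle | CC/C(C)=C/C(=O)O[C@@H]1[C@H](C)C[C@H]2O[C@]1(O)[C@@H](O)[C@@]1(C)CC[C@H](O1)C(C)(C)/C=C/[C@H](C)[C@@H]2O[Si](C)(C)C(C)(C)C | intermediate
22 | 2-hydroxy (2S) precursor of the target | CC/C(C)=C/C(=O)O[C@@H]1[C@H](C)C[C@H]2O[C@]1(O)[C@@H](O)[C@@]1(C)CC[C@H](O1)C(C)(C)/C=C/[C@H](C)[C@@H]2O | intermediate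
23 | tonantzitlolone A | CC/C(C)=C/C(=O)O[C@@H]1[C@H](C)C[C@H]2O[C@]1(O)[C@@H](O)[C@@]1(C)CC[C@H](O1)C(C)(C)/C=C/[C@H](C)C2=O | target

---

**Total steps:** 17. **Longest linear sequence:** 13 (steps 5–17; branch A joins at step 11 after 4 steps).

**Three steps most likely to fail, with fallbacks**

1. **Step 1 (enantioselective (4+3), new method).** Enantioselectivity is unproven and the regiochemistry rests on a steric argument; the hindered regioisomer or furan C-alkylation may compete. Fallback: run the cycloaddition racemically under standard Et3N/CF3CH2OH conditions and take absolute configuration from a resolution instead — lipase-mediated kinetic acylation of rac-5 (or preparative chiral chromatography of 4) — before step 4.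

2. **Step 13 (C13 configuration by Shi epoxidation).** The catalyst must override any substrate bias for attack anti to the C14 methyl, and the glycal epoxide is labile. Fallback: accept substrate control (DMDO, expected to give mainly the 13-epi diol) and correct C13 during acylation, by Mitsunobu esterification with acid 20 (inversion) after ring closure, replacing step 15.

3. **Step 14 (RCM at a vinyl group on a quaternary carbon).** The neopentyl olefin may initiate or close poorly, or give E/Z mixtures. Fallback: change the ring-closing bond — form C4=C5 intermolecularly by Julia–Kocienski olefination of the C5 aldehyde with a C4 sulfone on the glycal fragment, convert the glycal C12–H into the 2-iodo-glycal, and close the macrocycle at C11–C12 by intramolecular Ni/Cr (Nozaki–Hiyama–Kishi) addition to the C11 aldehyde.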